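**Plan**
- Retrosynthesis: the MOM ether and tert-butyl ester come off last. The bond between pyranone C2 and the side-chain CH2 is then cut to a 2-iodochromone and a terminal oxirane, both electrophiles. C2–I goes back to C2–H, and the pyranone ring (O1–C2, C2–C3) back to an o-hydroxyacetophenone plus a one-carbon unit.
- Forward: the pyranone ring is closed first on the purchased benzene ring (enaminone cyclisation), the 5-OH is masked and C2 is iodinated. The C9 chain oxirane is made in parallel, the two halves are joined by a nickel/iodide reductive coupling, and one acid step frees 5-OH and CO2H.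
- Enabling feature: C2 of the 4H-pyran-4-one ring is the O1-bearing β-carbon of the vinylogous ester O1–C2=C3–C4=O, so its C–H can be metalated and its C–I bond is an activated sp2 electrophile. The side-chain pair CH2–CH(OH) is the open form of a monosubstituted oxirane, so two electrophilic carbons are united reductively.
- Stereochemistry: the only stereocentre (C8 of the nonanoate chain, R) comes from hydrolytic kinetic resolution of the racemic oxirane. The coupling forms the bond at the neighbouring CH2 and never breaks the C8–O bond.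

Key step: step 7

Assumption: the (R,R)-(salen)Co catalyst is taken to leave the 2R alkyloxirane unhydrolysed, the usual sense for alkyl oxiranes; if the sense were opposite, the antipodal catalyst would be used.

**Step 1**
Reactants: 1 1-(2,6-dihydroxy-4-methoxyphenyl)ethan-1-one
Product: 3 5-hydroxy-7-methoxy-4H-chromen-4-one, via enaminone 2 (not isolated)
Conditions: DMF-DMA (2 equiv), toluene, 90 °C; then conc. HCl, CH2Cl2, 40 °C
Reagents that add atoms: N,N-dimethylformamide dimethyl acetal (COC(OC)N(C)C)
Why: Condensation of the acetyl CH3 with the amide acetal gives the β-dimethylaminoenone, and acid-promoted intramolecular oxa-Michael addition of either of the two equivalent ortho-OH groups with loss of dimethylamine closes the 4-pyranone ring (enaminone chromone synthesis).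

**Step 2**
Reactants: 3 5-hydroxy-7-methoxy-4H-chromen-4-one
Product: 4 7-methoxy-5-(methoxymethoxy)-4H-chromen-4-one
Conditions: NaH, MOMCl, DMF, 0 °C → rt
Reagents that add atoms: chloromethyl methyl ether (COCCl)
Why: Williamson-type O-alkylation of the sodium phenoxide, the only acidic site, masks the chelated 5-OH as an acetal that should tolerate the amide base of step 3 and the reductive conditions of step 7 and fall off in acid in step 8.

**Step 3**
Reactants: 4 7-methoxy-5-(methoxymethoxy)-4H-chromen-4-one
Product: 6 2-iodo-7-methoxy-5-(methoxymethoxy)-4H-chromen-4-one, via C2-zincated chromone 5 (not isolated)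
Conditions: TMP2Zn·2MgCl2·2LiCl (0.6 equiv), THF, −30 °C; then I2, THF, −30 → 0 °C
Reagents that add atoms: iodine (II)
Why: Deprotonative zincation with a Lewis-acid-containing TMP-zinc base should take the C2–H, which carbonyl complexation makes pyrylium-ylide-like, to give a zinc species that does not ring-open as a lithium one would, and iodinolysis then places iodine at C2.

**Step 4**
Reactants: 7 non-8-enoic acid
Product: 8 tert-butyl non-8-enoate
Conditions: tert-butyl 2,2,2-trichloroacetimidate, BF3·OEt2 (cat.), cyclohexane/CH2Cl2, rt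
Reagents that add atoms: tert-butyl 2,2,2-trichloroacetimidate (CC(C)(C)OC(=N)C(Cl)(Cl)Cl)
Why: Acid-catalysed O-alkylation of the carboxylic acid by the trichloroacetimidate (tert-butyl cation transfer) should give the ester without touching the terminal alkene.

**Step 5**
Reactants: 8 tert-butyl non-8-enoate
Product: 9 rac-tert-butyl 7-(oxiran-2-yl)heptanoate
Conditions: mCPBA, NaHCO3, CH2Cl2, 0 °C → rt
Reagents that add atoms: 3-chloroperoxybenzoic acid (OOC(=O)c1cccc(Cl)c1)
Why: Prilezhaev epoxidation of the monosubstituted alkene by the peracid, with the ester inert.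

**Step 6**
Reactants: 9 rac-tert-butyl 7-(oxiran-2-yl)heptanoate
Product: 10 tert-butyl 7-[(2R)-oxiran-2-yl]heptanoate
Conditions: (R,R)-(salen)Co(III)OAc (0.5 mol %), H2O (0.55 equiv), THF (minimal), 0 °C → rt
Reagents that add atoms: none
Why: Jacobsen hydrolytic kinetic resolution, in which the chiral cobalt catalyst hydrolyses the 2S oxirane much faster than the 2R one, so that at just over half conversion the recovered epoxide should be the R enantiomer that fixes the future C8 configuration.

**Step 7**
Reactants: 6 2-iodo-7-methoxy-5-(methoxymethoxy)-4H-chromen-4-one; 10 tert-butyl 7-[(2R)-oxiran-2-yl]heptanoate (1.5 equiv)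
Product: 12 tert-butyl (8R)-8-hydroxy-9-[7-methoxy-5-(methoxymethoxy)-4-oxo-4H-chromen-2-yl]nonanoate, via iodohydrin 11 (not isolated)
Conditions: NiCl2·glyme (10 mol %), 2,2'-bipyridine (10 mol %), NaI (0.5 equiv), Et3N·HCl (1.0 equiv), Mn powder (2 equiv), DMPU, 25 °C
Reagents that add atoms: none
Why: Iodide with Et3NH+ opens oxirane 10 by SN2 attack at its unsubstituted CH2 to give iodohydrin 11; (bpy)Ni(0) inserts into the C2–I bond of 6, the primary radical released from 11 by halogen abstraction at nickel is captured by the chromon-2-yl–Ni(II) species, and reductive elimination from Ni(III) forms the C2–CH2 bond while Mn returns nickel to Ni(0). The closest known reaction type is the nickel/iodide co-catalysed reductive cross-electrophile coupling of terminal epoxides with aryl and alkenyl halides, which gives the linear ArCH2CH(OH)R alcohols, a reductive union of two electrophilic carbons. No ring is closed and no stereocentre is created: C8 is imported from 10, its C–O bond is never broken and the radical sits on the neighbouring carbon, so the R configuration should be carried over unchanged. The step needs regioselective opening at CH2, secured by the steric bias of a monosubstituted oxirane towards iodide, and cross- over homo-coupling, secured by the different activation of the two partners (two-electron oxidative addition for the activated sp2 C2–I bond, the only carbon–halogen bond of 6; one-electron activation for the sp3 C–I bond of 11). Direct addition of the same radical to C2 of 6 followed by loss of an iodine atom would converge on the same product, and the tert-butyl ester, MOM acetal and pyranone carbonyl should be inert to Mn/Ni at room temperature.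

**Step 8**
Reactants: 12 tert-butyl (8R)-8-hydroxy-9-[7-methoxy-5-(methoxymethoxy)-4-oxo-4H-chromen-2-yl]nonanoate
Product: 13 (8R)-8-hydroxy-9-(5-hydroxy-7-methoxy-4-oxo-4H-chromen-2-yl)nonanoic acid (penithochromone S)
Conditions: TFA/CH2Cl2/H2O (10:10:1), 0 °C → rt; brief aq. NaHCO3/MeOH, then acidify to pH 3
Reagents that add atoms: none
Why: Brønsted acidolysis in which the aryl methoxymethyl acetal peri to the C4 carbonyl hydrolyses and the tert-butyl ester cleaves to isobutene, while the secondary carbinol and the chromone should be stable at room temperature, so both masks fall in one operation without touching C8.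

**Compound list**
1 | 1-(2,6-dihydroxy-4-methoxyphenyl)ethan-1-one | COc1cc(O)c(C(C)=O)c(O)c1 | starting material
2 | (E)-1-(2,6-dihydroxy-4-methoxyphenyl)-3-(dimethylamino)prop-2-en-1-one | COc1cc(O)c(C(=O)/C=C/N(C)C)c(O)c1 | intermediate (not isolated)
3 | 5-hydroxy-7-methoxy-4H-chromen-4-one | COc1cc(O)c2c(=O)ccoc2c1 | intermediate
4 | 7-methoxy-5-(methoxymethoxy)-4H-chromen-4-one | COCOc1cc(OC)cc2occc(=O)c12 | intermediate
5 | bis[7-methoxy-5-(methoxymethoxy)-4-oxo-4H-chromen-2-yl]zinc (MgCl2/LiCl complex; C2-zincated chromone) | COCOc1cc(OC)cc2oc([Zn]c3cc(=O)c4c(OCOC)cc(OC)cc4o3)cc(=O)c12 | intermediate (not isolated)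
6 | 2-iodo-7-methoxy-5-(methoxymethoxy)-4H-chromen-4-one | COCOc1cc(OC)cc2oc(I)cc(=O)c12 | intermediate
7 | non-8-enoic acid | C=CCCCCCCC(=O)O | starting material
8 | tert-butyl non-8-enoate | C=CCCCCCCC(=O)OC(C)(C)C | intermediate
9 | rac-tert-butyl 7-(oxiran-2-yl)heptanoate | CC(C)(C)OC(=O)CCCCCCC1CO1 | intermediate
10 | tert-butyl 7-[(2R)-oxiran-2-yl]heptanoate | CC(C)(C)OC(=O)CCCCCC[C@@H]1CO1 | intermediate
11 | tert-butyl (8R)-8-hydroxy-9-iodononanoate | IC[C@H](O)CCCCCCC(=O)OC(C)(C)C | intermediate (not isolated)
12 | tert-butyl (8R)-8-hydroxy-9-[7-methoxy-5-(methoxymethoxy)-4-oxo-4H-chromen-2-yl]nonanoate | COc1cc(OCOC)c2c(=O)cc(C[C@H](O)CCCCCCC(=O)OC(C)(C)C)oc2c1 | intermediate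
13 | (8R)-8-hydroxy-9-(5-hydroxy-7-methoxy-4-oxo-4H-chromen-2-yl)nonanoic acid (penithochromone S) | COc1cc(O)c2c(=O)cc(C[C@H](O)CCCCCCC(=O)O)oc2c1 | target

**Count**
Total steps: 8. Longest linear sequence: 5 steps (steps 1, 2, 3, 7, 8 from 1; equally steps 4, 5, 6, 7, 8 from 7).

**Steps most likely to fail**

Step 7. Reductive homodimerisation or protodeiodination of the chromonyl–nickel species, or addition–elimination of liberated triethylamine at C2, may outrun capture of the alkyl radical, and β-hydroxide elimination from the alkylnickel may compete. The fallback reverses the polarity of C2 through an acetylide and closes the pyranone ring late; it sets out from 10 and comes back at 13. Commercial 5-methoxybenzene-1,3-diol is protected (MOMCl, i-Pr2NEt, CH2Cl2) as 1-methoxy-3,5-bis(methoxymethoxy)benzene F1, which is lithiated between the two acetal oxygens (n-BuLi, THF, 0 °C) and formylated with DMF to 4-methoxy-2,6-bis(methoxymethoxy)benzaldehyde F2. Ethynylmagnesium bromide (THF, 0 °C) should give racemic 1-[4-methoxy-2,6-bis(methoxymethoxy)phenyl]prop-2-yn-1-ol F3. F3 is doubly deprotonated (n-BuLi, 2 equiv, THF, −78 °C) and, after BF3·OEt2, opens 10 at its CH2 (Yamaguchi–Hirao alkynylation) to give tert-butyl (8R)-8,12-dihydroxy-12-[4-methoxy-2,6-bis(methoxymethoxy)phenyl]dodec-10-ynoate F4 as a mixture of C12 epimers. MnO2 (CH2Cl2, rt) should oxidise only the benzylic-propargylic carbinol to tert-butyl (8R)-8-hydroxy-12-[4-methoxy-2,6-bis(methoxymethoxy)phenyl]-12-oxododec-10-ynoate F5. TFA/CH2Cl2/H2O then removes both MOM groups and the tert-butyl ester, and either freed phenol closes the pyranone by 6-endo-dig oxa-Michael addition, giving 13.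

Step 3. Metalation may occur at C3 or on the benzo ring instead of at C2, since the site depends on the base and Lewis acid pairing, and the vinylogous acyl iodide may decompose on isolation. The fallback needs no C2 halide; it sets out from 4 and 10 and comes back at 12. Oxirane 10 is opened with LiI/AcOH (THF, rt) to iodohydrin 11, isolated this time, and silylated (TBSCl, imidazole, DMF) to tert-butyl (8R)-8-[(tert-butyldimethylsilyl)oxy]-9-iodononanoate F6. Tin-free Giese addition of the derived primary radical [(Me3Si)3SiH, AIBN, toluene, 80 °C] to the C2=C3 bond of 4 should give tert-butyl (8R)-8-[(tert-butyldimethylsilyl)oxy]-9-[7-methoxy-5-(methoxymethoxy)-4-oxo-3,4-dihydro-2H-chromen-2-yl]nonanoate F7, whose C2 epimers are of no consequence. Dehydrogenation (IBX, DMSO, 70 °C) restores the pyranone as tert-butyl (8R)-8-[(tert-butyldimethylsilyl)oxy]-9-[7-methoxy-5-(methoxymethoxy)-4-oxo-4H-chromen-2-yl]nonanoate F8, and HF·pyridine (THF, 0 °C) returns 12.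

Step 8. Acid may dehydrate the carbinol towards the conjugated 2-alkenylchromone, or the methoxymethyl and tert-butyl cations may alkylate the electron-rich benzo ring at C6/C8. The fallback replaces protic acidolysis by buffered silyl-transfer dealkylation; it sets out from 12 and comes back at 13. TMSOTf with 2,2'-bipyridyl (CH2Cl2, 0 °C → rt) should convert the aryl MOM ether into the aryl silyl ether and the tert-butyl ester into the silyl ester and cap the carbinol, giving trimethylsilyl (8R)-9-[7-methoxy-4-oxo-5-(trimethylsilyloxy)-4H-chromen-2-yl]-8-(trimethylsilyloxy)nonanoate F9. Hydrolysis in H2O/MeOH near pH 6 then gives 13.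

**Further compounds**
F1 | step 7 | 1-methoxy-3,5-bis(methoxymethoxy)benzene | COCOc1cc(OC)cc(OCOC)c1
F2 | step 7 | 4-methoxy-2,6-bis(methoxymethoxy)benzaldehyde | O=Cc1c(OCOC)cc(OC)cc1OCOC
F3 | step 7 | rac-1-[4-methoxy-2,6-bis(methoxymethoxy)phenyl]prop-2-yn-1-ol | C#CC(O)c1c(OCOC)cc(OC)cc1OCOC
F4 | step 7 | tert-butyl (8R)-8,12-dihydroxy-12-[4-methoxy-2,6-bis(methoxymethoxy)phenyl]dodec-10-ynoate | CC(C)(C)OC(=O)CCCCCC[C@@H](O)CC#CC(O)c1c(OCOC)cc(OC)cc1OCOC
F5 | step 7 | tert-butyl (8R)-8-hydroxy-12-[4-methoxy-2,6-bis(methoxymethoxy)phenyl]-12-oxododec-10-ynoate | CC(C)(C)OC(=O)CCCCCC[C@@H](O)CC#CC(=O)c1c(OCOC)cc(OC)cc1OCOC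
F6 | step 3 | tert-butyl (8R)-8-[(tert-butyldimethylsilyl)oxy]-9-iodononanoate | IC[C@H](O[Si](C)(C)C(C)(C)C)CCCCCCC(=O)OC(C)(C)C
F7 | step 3 | tert-butyl (8R)-8-[(tert-butyldimethylsilyl)oxy]-9-[7-methoxy-5-(methoxymethoxy)-4-oxo-3,4-dihydro-2H-chromen-2-yl]nonanoate | COCOc1cc(OC)cc2OC(C[C@H](O[Si](C)(C)C(C)(C)C)CCCCCCC(=O)OC(C)(C)C)CC(=O)c12
F8 | step 3 | tert-butyl (8R)-8-[(tert-butyldimethylsilyl)oxy]-9-[7-methoxy-5-(methoxymethoxy)-4-oxo-4H-chromen-2-yl]nonanoate | COc1cc(OCOC)c2c(=O)cc(C[C@H](O[Si](C)(C)C(C)(C)C)CCCCCCC(=O)OC(C)(C)C)oc2c1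
F9 | step 8 | trimethylsilyl (8R)-9-[7-methoxy-4-oxo-5-(trimethylsilyloxy)-4H-chromen-2-yl]-8-(trimethylsilyloxy)nonanoate | COc1cc(O[Si](C)(C)C)c2c(=O)cc(C[C@H](O[Si](C)(C)C)CCCCCCC(=O)O[Si](C)(C)C)oc2c1
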